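(The earlier runs and the new flask were generated by integration on assumed constants; noise was put on by code.)

After 20.0 s the amber flask stops moving: target reads 19.5 % there and 20.1 % at 90.0 s, with 80.8 % of the starting material unreacted. The green run, with more second substrate and a higher temperature, sits lower. I therefore read both stalls as a race for partner, which I take as the limiting reagent, between starting material and second substrate.

| setting | amber | green | flask |
|---|---|---|---|
| starting material | 0.13 M | 0.13 M | 0.13 M |
| partner | 0.169 M | 0.169 M | 0.169 M |
| second substrate | 0.13 M | 0.20 M | 0.130 M |
| third substrate | 0.026 M | 0.026 M | 0.0260 M |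
| temperature | 60 °C | 66 °C | 60 °C |
| remark | the very flask that is asked about, followed so far | run made earlier |  |
| time |  |  | 2.0 min |

- amber (time / s: target / %, starting material / %): 10.0: 18.3, 82.7; 12.0: 17.9, 81.4; 20.0: 19.5, 81.4; 40.0: 20.4, 80.1; 60.0: 19.3, 80.4; 90.0: 20.1, 80.8
- green (time / s: target / %, starting material / %): 10.0: 11.9, 88.0; 20.0: 11.3, 88.5; 30.0: 12.3, 88.8; 50.0: 10.6, 88.0

(each reading ± 0.5 percentage points)

1. target, in percent of the starting material first charged, at 2.0 min
2. the remedy with the largest gain of target, or "none" below 2 percentage points (midnight / summer / spring / dawn / none)
3. target present, with what was taken out counted in, in percent of the starting material first charged, after spring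
4. target present, with what was taken out counted in, in percent of the starting material first charged, after dawn

- midnight: at 2.0 min raise the temperature by 10 K, then wait 40 s
- summer: change nothing and wait 40 s more
- spring: at 2.0 min add partner, 100 % of the amount charged, then wait 40 s
- dawn: at 2.0 min take out 90 % of the target then present, then wait 40 s

- what is taken out of target is counted as made
- the earlier runs were read with a standard deviation of 0.5 percentage points
- additions bring no volume worth counting

If it is a race, the plateau fraction p should follow r, the partner charged per second substrate charged. I divide one by the other, using the readings from 20.0 s on in amber and all four in green: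

amber: p = 19.8 %, r = 1.30, σ = p/r = 0.153

green: p = 11.5 %, r = 0.845, σ = p/r = 0.136

So σ, the fraction of starting material won per equivalent of partner reckoned on second substrate, is a crude selectivity factor. One number nearly carries both runs, but green's σ reads lower by 10.6 %, and green differs in temperature as well, so I can't tell the two settings apart from these runs.

My reckoning gives 19.8 % now, and I expect no gain from waiting, heating or taking target out, so dawn stays at 19.8 %. For spring, with the second substrate counted at its full charge:

p = σ × r × (1 + added share) = 39.7 %

The forecast gives 19.8 %, spring, 88 % after spring, which is above mine, and 19.9 % after dawn, on the reading that “the partner is exhausted by competition”.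

The flask gives 19.5 %, and spring is best, reaching 58.0 % for a gain of 38 percentage points, while dawn stays at 19.5 %.

starting material + partner → target (k = 0.930 M⁻¹ s⁻¹, Ea = 43.0 kJ mol⁻¹); second substrate + partner → second product (k = 7.50 M⁻¹ s⁻¹, Ea = 57.0 kJ mol⁻¹); third substrate + partner → third product (k = 0.670 M⁻¹ s⁻¹, Ea = 40.0 kJ mol⁻¹); partner ⇌ dormant form (K = 0.350, k = 0.150 s⁻¹, Ea = 91.0 kJ mol⁻¹, ΔH = −30.0 kJ mol⁻¹); 2 partner → self-condensation product (k = 1.30 M⁻¹ s⁻¹, Ea = 52.0 kJ mol⁻¹); (constants at 60 °C) At 2.00 min the flask holds 0.0163 M of self-condensation product, two partner each, which is 19.3 % of the partner charged. The σ of 0.153 gave 39.7 % for spring, 18 points under the flask. For the neighbour charged with 0.042 M of partner it gives 4.93 % of target, and that neighbour holds 3.75 % of target.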